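A direct plan would make the resorcylate ring first (polyketide-type aldol of a triketo ester to benzyl ester A1) and then grow C1–C4 on it: lateral lithiation/carboxylation to arylacetic acid A2, enantioselective C-methylation to A3, diazoketone A4, copper-carbenoid O–H insertion of the second acid, and hydrogenolysis to the lactol.
Its weakest steps would be (a) the methylation of A2 with a stoichiometric chiral lithium amide and excess n-BuLi: this is the only source of C4, on a di-ortho-substituted arylacetate that also carries a benzyl ester, so ee and chemoselectivity would be left to chance;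
(b) the diazomethane acylation to A4 and the carbenoid insertion after it: hazardous, and run on precious late material where an enolisable α-aryl ketone and three free OH groups compete;
(c) the opening dianion acylation to A1 and the four steps that turn one aryl methyl group into a three-carbon chain: a low-yielding start and many steps for little gain in complexity.

**Plan of the new route** (isochromanone numbering: C1 lactone carbonyl, O2, C3 hemiketal, C4, C4a, C5–C8, C8a)
Cuts, in retrosynthetic order: O2–C3 (lactol to open keto acid); the ester bond CH2–O (to a chloromethyl ketone and the free trimethylresorcylic acid); ring A across C4a–C5 and C8–C8a (to an ynoate holding C1, C8a, C4a, C4, C3 and a vinylketene acetal holding C5–C8); C3–C4 (to an allenylzinc from (R)-but-3-yn-2-ol and chloroacetaldehyde).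
Feature used: ring A carries oxygen at C8 and C6 with C7–H between them and the carboxyl carbon C1 on C8a. That is the imprint of a β-keto-ester-derived vinylketene acetal (C5–C8) on an ynoate (C1–C8a≡C4a), so one [4+2]/elimination step makes the whole penta-substituted ring.
Order of rings: neither ring of the core exists before step 7. Ring A is then made in one step from two open-chain pieces around the finished C4 stereocentre, and ring B closes in the last step. Ring B is therefore still the last ring to close, as in the direct plan: an earlier closure would place the C3 carbonyl next to C4 while C4 still bears an acceptor π-system, and no safe way round this was found.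
The weak steps vanish: C4 is set by chirality transfer from a commercial alcohol before any arene or carbonyl is next to it; nothing is laterally lithiated or C-methylated; no diazo compound or carbenoid appears; the hindered acid enters as a plain carboxylate nucleophile.

Key step: step 7

Remark: C3 is a hemiketal carbon that equilibrates through the open keto acid, so only C4 has to be set; the (3R) centre is taken to follow under thermodynamic control (3-OH trans to 4-CH3).
Remark: chloroacetaldehyde is assumed to be used as the anhydrous monomer, freshly distilled from its commercial aqueous solution.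

Step 1
Reactants: 1 (R)-but-3-yn-2-ol
Product: 2 (R)-but-3-yn-2-yl methanesulfonate
Conditions: MsCl, Et3N, CH2Cl2, 0 °C
Reagents that add atoms: methanesulfonyl chloride, CS(=O)(=O)Cl
Why: O-sulfonylation of the secondary propargylic alcohol breaks no bond to the stereocentre and provides the leaving group for the anti SN2' oxidative addition of the next step.

Step 2
Reactants: 2 (R)-but-3-yn-2-yl methanesulfonate; 3 chloroacetaldehyde
Product: 5 (2S,3S)-1-chloro-3-methylpent-4-yn-2-ol, via allenylzinc reagent 4 (not isolated)
Conditions: Pd(OAc)2 (5 mol %), PPh3 (5 mol %), Et2Zn (3 equiv), THF, −78 → −20 °C; aq. NH4Cl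
Reagents that add atoms: none
Why: Marshall propargylation: zerovalent palladium (formed from Pd(OAc)2, PPh3 and Et2Zn) displaces the mesylate anti-SN2', transmetalation gives the configurationally defined allenylzinc 4, and its syn-SE2' addition to the aldehyde through a cyclic transition state transfers the chirality of 1 to the methyl-bearing carbon (C4 of the target, S); the anti carbinol centre formed alongside is erased later by oxidation.

Step 3
Reactants: 5 (2S,3S)-1-chloro-3-methylpent-4-yn-2-ol
Product: 6 triethyl{[(2S,3S)-1-chloro-3-methylpent-4-yn-2-yl]oxy}silane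
Conditions: Et3SiCl, imidazole, CH2Cl2, 0 °C → rt
Reagents that add atoms: chlorotriethylsilane, CC[Si](Cl)(CC)CC
Why: imidazole-promoted silylation masks the secondary OH for the acetylide chemistry and keeps the chlorohydrin from closing to an epoxide under base.

Step 4
Reactants: 6 triethyl{[(2S,3S)-1-chloro-3-methylpent-4-yn-2-yl]oxy}silane
Product: 7 tert-butyl (4S,5S)-6-chloro-4-methyl-5-[(triethylsilyl)oxy]hex-2-ynoate
Conditions: n-BuLi, THF, −78 °C; Boc2O, −78 °C; AcOH, −78 °C
Reagents that add atoms: di-tert-butyl dicarbonate, CC(C)(C)OC(=O)OC(=O)OC(C)(C)C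
Why: deprotonation of the terminal alkyne and C-acylation of the lithium acetylide with Boc2O should give the tert-butyl ynoate, and the cold acetic acid quench prevents alkoxide-induced ynoate–allenoate isomerisation at C4.

Step 5
Reactants: 8 methyl 3-oxopentanoate
Product: 9 methyl (2E)-3-methoxypent-2-enoate
Conditions: HC(OMe)3, H2SO4 (cat.), MeOH, rt; distillation
Reagents that add atoms: trimethyl orthoformate, COC(OC)OC
Why: acid-catalysed ketalisation of the β-keto ester by the orthoester and loss of methanol on distillation give the conjugated (E)-enol ether.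

Step 6
Reactants: 9 methyl (2E)-3-methoxypent-2-enoate
Product: 10 1,3-dimethoxy-1-[(trimethylsilyl)oxy]penta-1,3-diene (mixture of double-bond isomers, used crude)
Conditions: LiN(iPr)2, THF, −78 °C; Me3SiCl, −78 °C → rt
Reagents that add atoms: chlorotrimethylsilane, C[Si](C)(C)Cl
Why: kinetic γ-deprotonation of the vinylogous ester and O-silylation of the dienolate give a Brassard-type vinylketene acetal that carries C5–C8 of ring A with the C5 methyl group and both ring oxygens.

Step 7
Reactants: 7 tert-butyl (4S,5S)-6-chloro-4-methyl-5-[(triethylsilyl)oxy]hex-2-ynoate; 10 1,3-dimethoxy-1-[(trimethylsilyl)oxy]penta-1,3-diene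
Product: 12 tert-butyl 2-[(2S,3S)-4-chloro-3-hydroxybutan-2-yl]-6-hydroxy-4-methoxy-3-methylbenzoate, via cyclohexa-1,4-diene cycloadduct 11 (not isolated)
Conditions: 10 (2.5 equiv), toluene, 120 °C, sealed tube; then 1 M HCl, THF, rt
Reagents that add atoms: none
Why: Thermal [4+2] cycloaddition of the electron-rich vinylketene acetal 10 to ynoate 7 should give cyclohexa-1,4-diene 11, whose mixed silyl ketal is hydrolysed by the acid to a dienone that tautomerises to the phenol (net loss of methanol), while the same acid removes the triethylsilyl group. The closest known reaction type is the Diels–Alder/aromatisation of Brassard- and Chan-type dienes with simpler alkynoates to give salicylates. Ring A is closed by an intermolecular [4+2] (bonds C4a–C5 and C8–C8a) and aromatised by elimination; ring B is not formed here. No stereocentre is created (the two sp3 ring carbons of 11 disappear), and C4, only propargylic in 7 and benzylic in 12, is not enolisable under these neutral-then-acidic conditions. The step needs regioselectivity, which polarity should secure: the diene terminus C5 (largest HOMO coefficient) bonds to the β-carbon of the ynoate and the ketene-acetal carbon to the α-carbon, placing the C8 oxygen ortho to the carboxyl. It also needs the freed C3–OH not to lactonise, which the di-ortho-substituted tert-butyl ester, hydrogen-bonded to 8-OH, should prevent.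

Step 8
Reactants: 12 tert-butyl 2-[(2S,3S)-4-chloro-3-hydroxybutan-2-yl]-6-hydroxy-4-methoxy-3-methylbenzoate
Product: 13 tert-butyl 2-[(2S)-4-chloro-3-oxobutan-2-yl]-6-hydroxy-4-methoxy-3-methylbenzoate
Conditions: Dess–Martin periodinane (1.3 equiv), CH2Cl2, 0 °C → rt
Reagents that add atoms: none
Why: Dess–Martin oxidation converts the secondary alcohol into the ketone without any base, so the now enolisable C4 (its di-ortho-substituted aryl group twisted out of conjugation) should keep its configuration, and the chelated, ester-deactivated phenol should not be attacked.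

Step 9
Reactants: 14 methyl 2,4-dihydroxy-3,6-dimethylbenzoate
Product: 15 methyl 3-formyl-4,6-dihydroxy-2,5-dimethylbenzoate
Conditions: Cl2CHOMe, TiCl4, CH2Cl2, 0 °C; H2O
Reagents that add atoms: dichloromethyl methyl ether, COC(Cl)Cl; water, O
Why: Rieche formylation (electrophilic substitution by the TiCl4-activated dichloromethyl ether) can only occur at the one free ring position, ortho to 4-OH and para to 2-OH, and hydrolysis of the α-chloro ether gives the aldehyde.

Step 10
Reactants: 15 methyl 3-formyl-4,6-dihydroxy-2,5-dimethylbenzoate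
Product: 16 methyl 2,4-dihydroxy-3,5,6-trimethylbenzoate
Conditions: Et3SiH (2.5 equiv), CF3CO2H, CH2Cl2, rt
Reagents that add atoms: none
Why: ionic hydrogenation: two hydride transfers from the silane to the hydroxy-activated aldehyde, via the benzylic cation, give the third ring methyl group and leave the ester and phenols untouched.

Step 11
Reactants: 16 methyl 2,4-dihydroxy-3,5,6-trimethylbenzoate
Product: 17 2,4-dihydroxy-3,5,6-trimethylbenzoic acid
Conditions: conc. H2SO4, 0 °C → rt; ice–water
Reagents that add atoms: water, O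
Why: ester hydrolysis through the acylium ion (AAc1), the pathway open to 2,6-disubstituted benzoates that resist saponification; the ring has no free position to sulfonate and the cold acid should avoid decarboxylation.

Step 12
Reactants: 13 tert-butyl 2-[(2S)-4-chloro-3-oxobutan-2-yl]-6-hydroxy-4-methoxy-3-methylbenzoate; 17 2,4-dihydroxy-3,5,6-trimethylbenzoic acid
Product: 18 tert-butyl 2-[(2S)-4-(2,4-dihydroxy-3,5,6-trimethylbenzoyloxy)-3-oxobutan-2-yl]-6-hydroxy-4-methoxy-3-methylbenzoate
Conditions: 17 (1.3 equiv), KHCO3 (1.2 equiv), NaI (10 mol %), DMF, rt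
Reagents that add atoms: none
Why: SN2 alkylation of a carboxylate by an α-chloro ketone (phenacyl-ester formation): the hindered acid reacts as the nucleophile and needs no activation, hydrogencarbonate deprotonates only the carboxyl group, and so weak a base should not enolise the α-aryl ketone at C4.

Step 13
Reactants: 18 tert-butyl 2-[(2S)-4-(2,4-dihydroxy-3,5,6-trimethylbenzoyloxy)-3-oxobutan-2-yl]-6-hydroxy-4-methoxy-3-methylbenzoate
Product: 20 [(3R,4S)-3,8-dihydroxy-6-methoxy-4,5-dimethyl-1-oxo-3,4-dihydro-1H-isochromen-3-yl]methyl 2,4-dihydroxy-3,5,6-trimethylbenzoate, via open keto acid 19 (not isolated)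
Conditions: CF3CO2H–CH2Cl2 (1:4), 0 °C → rt
Reagents that add atoms: none
Why: acidolysis of the tert-butyl ester (alkyl–oxygen cleavage, loss of isobutene) frees keto acid 19, which closes by ring–chain tautomerism (carboxyl adds to the C3 ketone); the hemiketal centre should settle as (3R) with 3-OH trans to 4-CH3, and no base touches C4.

**Compound list**
1 | (R)-but-3-yn-2-ol | C#C[C@@H](C)O | starting material
2 | (R)-but-3-yn-2-yl methanesulfonate | C#C[C@@H](C)OS(C)(=O)=O | intermediate
3 | chloroacetaldehyde | O=CCCl | starting material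
4 | ethyl[(aS)-buta-1,2-dien-1-yl]zinc | CC=C=C[Zn]CC | intermediate
5 | (2S,3S)-1-chloro-3-methylpent-4-yn-2-ol | C#C[C@H](C)[C@H](O)CCl | intermediate
6 | triethyl{[(2S,3S)-1-chloro-3-methylpent-4-yn-2-yl]oxy}silane | C#C[C@H](C)[C@H](O[Si](CC)(CC)CC)CCl | intermediate
7 | tert-butyl (4S,5S)-6-chloro-4-methyl-5-[(triethylsilyl)oxy]hex-2-ynoate | CC(C)(C)OC(=O)C#C[C@H](C)[C@H](O[Si](CC)(CC)CC)CCl | intermediate
8 | methyl 3-oxopentanoate | CCC(=O)CC(=O)OC | starting material
9 | methyl (2E)-3-methoxypent-2-enoate | CC/C(OC)=C\C(=O)OC | intermediate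
10 | 1,3-dimethoxy-1-[(trimethylsilyl)oxy]penta-1,3-diene (mixture of double-bond isomers) | CC=C(OC)C=C(OC)O[Si](C)(C)C | intermediate
11 | tert-butyl 2-[(2S,3S)-4-chloro-3-[(triethylsilyl)oxy]butan-2-yl]-4,6-dimethoxy-3-methyl-6-[(trimethylsilyl)oxy]cyclohexa-1,4-diene-1-carboxylate (mixture at the two ring sp3 carbons) | CC(C)(C)OC(=O)C1=C([C@H](C)[C@H](O[Si](CC)(CC)CC)CCl)C(C)C(OC)=CC1(OC)O[Si](C)(C)C | intermediate
12 | tert-butyl 2-[(2S,3S)-4-chloro-3-hydroxybutan-2-yl]-6-hydroxy-4-methoxy-3-methylbenzoate | CC(C)(C)OC(=O)c1c(O)cc(OC)c(C)c1[C@H](C)[C@H](O)CCl | intermediate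
13 | tert-butyl 2-[(2S)-4-chloro-3-oxobutan-2-yl]-6-hydroxy-4-methoxy-3-methylbenzoate | CC(C)(C)OC(=O)c1c(O)cc(OC)c(C)c1[C@H](C)C(=O)CCl | intermediate
14 | methyl 2,4-dihydroxy-3,6-dimethylbenzoate | COC(=O)c1c(C)cc(O)c(C)c1O | starting material
15 | methyl 3-formyl-4,6-dihydroxy-2,5-dimethylbenzoate | COC(=O)c1c(C)c(C=O)c(O)c(C)c1O | intermediate
16 | methyl 2,4-dihydroxy-3,5,6-trimethylbenzoate | COC(=O)c1c(C)c(C)c(O)c(C)c1O | intermediate
17 | 2,4-dihydroxy-3,5,6-trimethylbenzoic acid | OC(=O)c1c(C)c(C)c(O)c(C)c1O | intermediate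
18 | tert-butyl 2-[(2S)-4-(2,4-dihydroxy-3,5,6-trimethylbenzoyloxy)-3-oxobutan-2-yl]-6-hydroxy-4-methoxy-3-methylbenzoate | CC(C)(C)OC(=O)c1c(O)cc(OC)c(C)c1[C@H](C)C(=O)COC(=O)c1c(C)c(C)c(O)c(C)c1O | intermediate
19 | 2-[(2S)-4-(2,4-dihydroxy-3,5,6-trimethylbenzoyloxy)-3-oxobutan-2-yl]-6-hydroxy-4-methoxy-3-methylbenzoic acid | OC(=O)c1c(O)cc(OC)c(C)c1[C@H](C)C(=O)COC(=O)c1c(C)c(C)c(O)c(C)c1O | intermediate
20 | [(3R,4S)-3,8-dihydroxy-6-methoxy-4,5-dimethyl-1-oxo-3,4-dihydro-1H-isochromen-3-yl]methyl 2,4-dihydroxy-3,5,6-trimethylbenzoate | COc1cc(O)c2c(c1C)[C@H](C)[C@](O)(COC(=O)c1c(C)c(C)c(O)c(C)c1O)OC2=O | target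

**Step count and risks**
Total: 13 steps. Longest linear sequence: 8 steps (steps 1, 2, 3, 4, 7, 8, 12, 13).

Steps most likely to fail:

1. Step 7. The cycloaddition may be slow, because the new C4a–C5 bond joins a carbon bearing a branched chain to a methyl-bearing diene terminus; the diene may then desilylate or rearrange faster than it adds, and long heating may isomerise the ynoate to the allenoate with loss of C4. Fallback, from 6 and back at 12: the ring would be built at the aldehyde oxidation level, where the dienophile is far more electrophilic and less hindered. Lithiation of 6 (n-BuLi, THF, −78 °C) and formylation with DMF would give (4S,5S)-6-chloro-4-methyl-5-[(triethylsilyl)oxy]hex-2-ynal F1. Its cycloaddition with 10 (toluene, 40–60 °C) and aromatisation on silica gel (silyl ether at C3 kept) would give 2-[(2S,3S)-4-chloro-3-[(triethylsilyl)oxy]butan-2-yl]-6-hydroxy-4-methoxy-3-methylbenzaldehyde F2. Chlorite oxidation (NaClO2, NaH2PO4, 2-methylbut-2-ene) would give 2-[(2S,3S)-4-chloro-3-[(triethylsilyl)oxy]butan-2-yl]-6-hydroxy-4-methoxy-3-methylbenzoic acid F3, and O-tert-butyl-N,N'-diisopropylisourea would give tert-butyl 2-[(2S,3S)-4-chloro-3-[(triethylsilyl)oxy]butan-2-yl]-6-hydroxy-4-methoxy-3-methylbenzoate F4. 1 M HCl in THF would then remove the silyl group and return to 12.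

2. Step 2. The anhydrous chloroaldehyde may self-condense or polymerise, and ethyl transfer from zinc may compete with allenyl transfer. Fallback, from 2 and back at 6: the oxygen would be carried through the C–C bond formation and the chloride introduced afterwards. The same palladium/zinc propargylation with (4-methoxybenzyloxy)acetaldehyde, a stable α-alkoxy aldehyde, would give (2S,3S)-1-[(4-methoxybenzyl)oxy]-3-methylpent-4-yn-2-ol F5. Et3SiCl/imidazole would give triethyl{[(2S,3S)-1-[(4-methoxybenzyl)oxy]-3-methylpent-4-yn-2-yl]oxy}silane F6, DDQ in wet CH2Cl2 would give (2S,3S)-3-methyl-2-[(triethylsilyl)oxy]pent-4-yn-1-ol F7, and PPh3/CCl4 (Appel reaction) would give 6.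

3. Step 12. Substitution by the intramolecularly hydrogen-bonded, di-ortho-substituted carboxylate may be sluggish, so that O-alkylation of a phenoxide and slow base-mediated epimerisation at C4 gain ground. Fallback, from 13 and 17 and back at 18: the polarity would be reversed, so that the side chain provides the alcohol and the acid the acyl donor under neutral conditions. Sodium formate in aqueous ethanol (60 °C) would convert 13 into tert-butyl 2-[(2S)-4-hydroxy-3-oxobutan-2-yl]-6-hydroxy-4-methoxy-3-methylbenzoate F8. Acid 17 would be converted with acetone, (CF3CO)2O and CF3CO2H into 7-hydroxy-2,2,5,6,8-pentamethyl-4H-1,3-benzodioxin-4-one F9. Irradiation of F9 (300 nm, CH2Cl2) in the presence of F8 would generate the quinoketene, which acylates the primary alcohol and gives 18.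

**Further compounds**
F1 | step 7 | (4S,5S)-6-chloro-4-methyl-5-[(triethylsilyl)oxy]hex-2-ynal | O=CC#C[C@H](C)[C@H](O[Si](CC)(CC)CC)CCl
F2 | step 7 | 2-[(2S,3S)-4-chloro-3-[(triethylsilyl)oxy]butan-2-yl]-6-hydroxy-4-methoxy-3-methylbenzaldehyde | O=Cc1c(O)cc(OC)c(C)c1[C@H](C)[C@H](O[Si](CC)(CC)CC)CCl
F3 | step 7 | 2-[(2S,3S)-4-chloro-3-[(triethylsilyl)oxy]butan-2-yl]-6-hydroxy-4-methoxy-3-methylbenzoic acid | OC(=O)c1c(O)cc(OC)c(C)c1[C@H](C)[C@H](O[Si](CC)(CC)CC)CCl
F4 | step 7 | tert-butyl 2-[(2S,3S)-4-chloro-3-[(triethylsilyl)oxy]butan-2-yl]-6-hydroxy-4-methoxy-3-methylbenzoate | CC(C)(C)OC(=O)c1c(O)cc(OC)c(C)c1[C@H](C)[C@H](O[Si](CC)(CC)CC)CCl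
F5 | step 2 | (2S,3S)-1-[(4-methoxybenzyl)oxy]-3-methylpent-4-yn-2-ol | C#C[C@H](C)[C@H](O)COCc1ccc(OC)cc1
F6 | step 2 | triethyl{[(2S,3S)-1-[(4-methoxybenzyl)oxy]-3-methylpent-4-yn-2-yl]oxy}silane | C#C[C@H](C)[C@H](O[Si](CC)(CC)CC)COCc1ccc(OC)cc1
F7 | step 2 | (2S,3S)-3-methyl-2-[(triethylsilyl)oxy]pent-4-yn-1-ol | C#C[C@H](C)[C@H](O[Si](CC)(CC)CC)CO
F8 | step 12 | tert-butyl 2-[(2S)-4-hydroxy-3-oxobutan-2-yl]-6-hydroxy-4-methoxy-3-methylbenzoate | CC(C)(C)OC(=O)c1c(O)cc(OC)c(C)c1[C@H](C)C(=O)CO
F9 | step 12 | 7-hydroxy-2,2,5,6,8-pentamethyl-4H-1,3-benzodioxin-4-one | CC1(C)OC(=O)c2c(C)c(C)c(O)c(C)c2O1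
A1 | direct plan | benzyl 2,4-dihydroxy-5,6-dimethylbenzoate | Cc1c(O)cc(O)c(C(=O)OCc2ccccc2)c1C
A2 | direct plan | 2-[3-(benzyloxy)-2-(benzyloxycarbonyl)-5-methoxy-6-methylphenyl]acetic acid | COc1cc(OCc2ccccc2)c(C(=O)OCc2ccccc2)c(CC(=O)O)c1C
A3 | direct plan | (2S)-2-[3-(benzyloxy)-2-(benzyloxycarbonyl)-5-methoxy-6-methylphenyl]propanoic acid | COc1cc(OCc2ccccc2)c(C(=O)OCc2ccccc2)c([C@H](C)C(=O)O)c1C
A4 | direct plan | benzyl 2-(benzyloxy)-6-[(2S)-4-diazo-3-oxobutan-2-yl]-4-methoxy-5-methylbenzoate | COc1cc(OCc2ccccc2)c(C(=O)OCc2ccccc2)c([C@H](C)C(=O)C=[N+]=[N-])c1C
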